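The readings are calculated with made-up constants; scatter was added.

The ratio of [reagent]·[catalyst]·time in blue to the same product in Thursday's run at its last reading, 50.0 s, comes to 21.3, and two chemists drew opposite conclusions from it.

all flasks: catalyst 0.34 mol%
- Thursday's: substrate 0.075 M; reagent 0.20 equiv; run made earlier
- amber: substrate 0.050 M; reagent 0.200 equiv; time 4.0 min
- green: substrate 0.050 M; reagent 0.600 equiv; time 4.0 min
- blue: substrate 0.050 M; reagent 2.00 equiv; time 4.0 min
- ochre: substrate 0.050 M; reagent 5.00 equiv; time 4.0 min
- teal: substrate 0.050 M; reagent 15.0 equiv; time 4.0 min

Thursday's run (percent of the substrate charged)

| time / s | target / % | substrate / % |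
|---|---|---|
| 10.0 | 1.2 | 98.4 |
| 15.0 | 2.8 | 97.8 |
| 20.0 | 2.4 | 97.6 |
| 30.0 | 4.3 | 95.9 |
| 40.0 | 3.9 | 95.0 |
| 50.0 | 4.7 | 94.4 |

(each reading ± 0.5 percentage points)

- amount of target at the end, in percent of the substrate charged for amber, green, blue, ochre, teal, in this order
- how the row runs (falls, then rises / rises, then falls / hardly changes / falls all the way / rises all the way)

- "hardly changes" means that all values lie within two and a half points (for a concentration: within two and a half percent of the largest)
- no earlier run changes the charge of catalyst; that part of a forecast is a guess

Both take the reaction as first order in substrate, reagent and catalyst, and both start from Thursday's last substrate reading, 94.4%, which, with its scatter, says that a substrate molecule had by then lived through 0.0576 of its lifetimes. Multiplying by the ratio gives 1.23 for blue, and this number is the dose, the count of substrate lifetimes that a flask offers with its reagent as charged, which grows in step with the equivalents.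

The first chemist follows a molecule to a single fork: once it has reacted it is target and stays target, so its chance of being target is 1 − e^(−dose), which is 70.8% for blue and can only climb along the row. The forecast stands on this side, with 8%, 21%, 52%, 78% and 90%, a row that rises all the way; its blue value lies below the chance just reckoned, and of its upper end it says “I therefore shade the high end down”.

The second chemist, whose reckoning I commit to, sends the molecule to another fork, supposing that target takes up reagent as readily as substrate does. Thursday's run cannot refute her, since at its small dose the share gone past target would be 0.166%, while a reading scatters by 0.5 percentage points. Her chance of finding a molecule as target is dose·e^(−dose), which is greatest at a dose of one, near 1.63 equivalents, and is 36.0% for blue, so her row climbs to a maximum and comes down again.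

The flask gives 8.07%, 19.7%, 32.0%, 15.5% and 0.0675%, so the row rises, then falls, although the first chemist's picture of reacted substrate staying target still holds in amber, where at 4.00 min nearly all of what had reacted stood as target, 8.07% beside 0.497% of over-reaction product.

    reagent + target → over-reaction product (k = 3.70 /M/min)
    substrate + reagent + catalyst ⇌ target + catalyst, rate k2*[substrate]*[reagent]*[catalyst] forward; the back reaction follows from the equilibrium constant (K = 34.0 /M, k = 23000 /M²/min)

At these charges the selectivity factor, k2[catalyst]/k1, is 1.06. Teal has a dose of 9.22, for which dose·e^(−dose) gives 0.0913%, and teal ended with 0.0675% of target.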